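## Retrosynthetic overview

1. The 14-membered ring is closed last, at C13–C14, not by the usual C1–C14 allylation or by RCM. A primary C13 radical adds to the β-carbon of an α-(sulfonylmethyl)butenolide and PhSO2• is expelled. This one step forms the macrocycle, the trans C14 centre and the exocyclic methylene.
2. The butenolide is the first ring formed. It comes from RCM of a 2-(sulfonylmethyl)acrylate of a bis-allylic alcohol, with C1 set by catalytic asymmetric vinylation of an enal.
3. The repeating CH(O)–CH=C(Me)–CH2 unit is a vinylogous-aldol retron. Two identical cycles (asymmetric vinylogous Mukaiyama aldol, acetylation, amide to aldehyde) set C9, C5 and two E-alkenes.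
4. The first enal, carrying the E C10=C11 alkene, comes from Zr-catalysed carboalumination of O-TBS-but-3-yn-1-ol.

Local numbering: C1 = lactone O–CH, C2=C3(Me), C4H2, C5(OAc), C6=C7(Me), C8H2, C9(OAc), C10=C11(Me), C12H2, C13H2, C14 = lactone β-CH. The target is 1S,5S,9S,14R, with all ring alkenes E and a trans-fused lactone.

Assumption: the chiral catalysts are purchased. Their sense of induction is assigned by analogy with simple enals. If it proves opposite, the antipodal catalyst is used.

## Route

**Step 1**
Reactants: 1, 3-methylbut-2-enoyl chloride; 2, morpholine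
Product: 3, 4-(3-methylbut-2-enoyl)morpholine
Conditions: Et3N, CH2Cl2, 0 °C → rt
Reagents that add atoms: none (both partners are numbered)
Why: Schotten–Baumann-type N-acylation of a secondary amine; no stereocentre is involved.

**Step 2**
Reactants: 3
Product: 4, 4-[1-(tert-butyldimethylsilyloxy)-3-methylbuta-1,3-dien-1-yl]morpholine (N,O-silyl dienyl ketene acetal)
Conditions: LDA, THF, −78 °C; TBSCl, DMPU, −78 °C → rt; used after short-path distillation
Reagents that add atoms: TBSCl, CC(C)(C)[Si](C)(C)Cl
Why: Only the γ-methyl protons are acidic, so LDA gives the extended amide dienolate, which the hard silyl chloride traps on oxygen (kinetic dienolate O-silylation).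

**Step 3**
Reactants: 5, tert-butyl(but-3-yn-1-yloxy)dimethylsilane
Product: 6, (E)-5-(TBSO)-3-methylpent-2-en-1-ol
Conditions: Me3Al, Cp2ZrCl2 (25 mol %), CH2Cl2, 0 °C → rt; then n-BuLi, (CH2O)n, THF, −30 °C → rt
Reagents that add atoms: trimethylaluminium, C[Al](C)C; paraformaldehyde, C=O
Why: Negishi carboalumination adds Me–Al syn with Al on the terminal carbon, and the alanate is hydroxymethylated with retention, which fixes E C10=C11 (C9 cis to the methyl).

**Step 4**
Reactants: 6
Product: 7, (E)-5-(TBSO)-3-methylpent-2-enal
Conditions: activated MnO2, CH2Cl2, rt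
Reagents that add atoms: none
Why: Neutral, chemoselective allylic oxidation that leaves the silyl ether and the alkene geometry intact.

**Step 5**
Reactants: 7; 4
Product: 8, (2E,5S,6E)-9-(TBSO)-5-hydroxy-3,7-dimethyl-1-(morpholin-4-yl)nona-2,6-dien-1-one
Conditions: SiCl4 (1.1 equiv), (S,S)-BINAM-derived pentamethylene-linked bisphosphoramide (5 mol %), i-Pr2NEt (10 mol %), CH2Cl2, −78 °C; aq. NaHCO3/KF
Reagents that add atoms: none (the TBS group of 4 is lost)
Why: In this Denmark-type vinylogous Mukaiyama aldol, the phosphoramide-bound silyl cation activates the enal and the s-trans dienolate attacks only through its γ-carbon, in an open transition state on the Si face, giving the S carbinol (target C9) and the E-enamide.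

**Step 6**
Reactants: 8
Product: 9, the 5-acetate of 8
Conditions: Ac2O, pyridine, DMAP (5 mol %), CH2Cl2, 0 °C
Reagents that add atoms: acetic anhydride, CC(=O)OC(C)=O
Why: O-acylation does not touch the C–O stereocentre, and the weakly acidic enamide γ-protons prevent vinylogous elimination.

**Step 7**
Reactants: 9
Product: 10, (2E,5S,6E)-5-acetoxy-9-(TBSO)-3,7-dimethylnona-2,6-dienal
Conditions: Cp2Zr(H)Cl (1.6 equiv), THF, rt, 20 min; H2O/silica gel
Reagents that add atoms: water, O (work-up hydrolysis of the Zr-hemiaminal/iminium may supply the aldehyde O)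
Why: Schwartz-reagent reduction of a tertiary amide stops at the aldehyde level, is selective for amides over esters, and does not hydrozirconate trisubstituted alkenes.

**Step 8**
Reactants: 10; 4
Product: 11, (2E,5S,6E,9S,10E)-9-acetoxy-13-(TBSO)-5-hydroxy-3,7,11-trimethyl-1-(morpholin-4-yl)trideca-2,6,10-trien-1-one
Conditions: as step 5
Reagents that add atoms: none
Why: This is a second catalyst-controlled vinylogous Mukaiyama aldol, where the 1,5-remote acetate centre exerts no bias, so Si-face attack sets 5S (target C5) and E C2=C3.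

**Step 9**
Reactants: 11
Product: 12, the 5,9-diacetate of 11
Conditions: Ac2O, pyridine, DMAP (5 mol %), CH2Cl2, 0 °C
Reagents that add atoms: acetic anhydride, CC(=O)OC(C)=O
Why: Simple acetylation that installs the second target ester, so no later protecting-group exchange is needed.

**Step 10**
Reactants: 12
Product: 13, (2E,5S,6E,9S,10E)-5,9-diacetoxy-13-(TBSO)-3,7,11-trimethyltrideca-2,6,10-trienal
Conditions: Cp2Zr(H)Cl (1.6 equiv), THF, rt; H2O/silica gel
Reagents that add atoms: water, O (as in step 7)
Why: The same amide-selective Schwartz reduction, under neutral conditions that avoid vinylogous E1cB loss of the δ-acetate.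

**Step 11**
Reactants: 13
Product: 14, (2E,5S,6E,9S,10E)-5,9-diacetoxy-13-hydroxy-3,7,11-trimethyltrideca-2,6,10-trienal
Conditions: HF·pyridine, pyridine/THF, 0 °C
Reagents that add atoms: none
Why: Buffered fluoride desilylation removes the primary TBS ether without acetate migration or enal elimination.

**Step 12**
Reactants: 14
Product: 15, (2E,5S,6E,9S,10E)-5,9-diacetoxy-13-iodo-3,7,11-trimethyltrideca-2,6,10-trienal
Conditions: I2, PPh3, imidazole, CH2Cl2, 0 °C
Reagents that add atoms: iodine, II
Why: Appel iodination of the only free, primary alcohol, placed here so that the base-sensitive butenolide never meets imidazole.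

**Step 13**
Reactants: 15
Product: 16, (3R,4E,7S,8E,11S,12E)-3-hydroxy-15-iodo-5,9,13-trimethylpentadeca-1,4,8,12-tetraene-7,11-diyl diacetate
Conditions: (CH2=CH)2Zn (from vinylMgBr/ZnCl2, dioxane, filtered), (+)-MIB (10 mol %), toluene, −20 → 0 °C
Reagents that add atoms: divinylzinc, C=C[Zn]C=C
Why: In this Noyori-type amino-alkoxide zinc-catalysed vinylation, the (+)-ligand delivers vinyl to the Re face of the enal, giving 3R (which becomes 1S of the target), and the organozinc ignores the acetates and the alkyl iodide.

**Step 14**
Reactants: 17, 2-(bromomethyl)acrylic acid; 18, sodium benzenesulfinate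
Product: 19, 2-[(phenylsulfonyl)methyl]acrylic acid
Conditions: MeOH, reflux; then 1 M HCl
Reagents that add atoms: none (both partners are numbered)
Why: S-alkylation of the sulfinate by the allylic bromide, where the SN2 and SN2′ pathways give the same product.

**Step 15**
Reactants: 16; 19
Product: 20, (3R,4E,7S,8E,11S,12E)-7,11-diacetoxy-15-iodo-5,9,13-trimethylpentadeca-1,4,8,12-tetraen-3-yl 2-[(phenylsulfonyl)methyl]prop-2-enoate
Conditions: DIC, DMAP (10 mol %), CH2Cl2, 0 °C; Et3N-deactivated silica
Reagents that add atoms: none (both partners are numbered)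
Why: Steglich esterification activates the acid rather than the labile bis-allylic C–O bond, so C1 is retained.

**Step 16**
Reactants: 20
Product: 21, (5S)-5-[(1E,4S,5E,8S,9E)-4,8-diacetoxy-12-iodo-2,6,10-trimethyldodeca-1,5,9-trien-1-yl]-3-[(phenylsulfonyl)methyl]furan-2(5H)-one
Conditions: Hoveyda–Grubbs II (10 mol %), 1,4-benzoquinone (20 mol %), degassed DCE, 60 °C, 5 mM
Reagents that add atoms: none (ethylene is lost)
Why: In this ring-closing metathesis, Ru loads on the only monosubstituted alkene and closes the five-membered ring onto the 2-substituted acrylate, while the trisubstituted alkenes are inert and the neutral conditions preserve the acidic C1–H centre.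

**Step 17 (key step)**
Reactants: 21
Product: 22, the target, (3aR,6E,8S,10E,12S,14E,15aS)-6,10,14-trimethyl-3-methylidene-2-oxo-2,3,3a,4,5,8,9,12,13,15a-decahydrocyclotetradeca[b]furan-8,12-diyl diacetate
Conditions: (Bu3Sn)2 (1.5 equiv), hν (sunlamp, Pyrex), degassed PhH, 80 °C; 21 added by syringe pump over 12 h to a final concentration of 1 mM; aq. KF work-up
Reagents that add atoms: none (I and PhSO2 are lost)
Why: Proposed new method: Bu3Sn• abstracts iodine; the nucleophilic primary C13 radical adds to the electrophilic β-carbon C14 on the face anti to the C1 side chain, as in intermolecular Giese additions to 5-substituted butenolides, setting 14R (trans); the resulting α-acyl radical expels PhSO2• to give the exocyclic methylene, and PhSO2• reacts with the ditin to regenerate Bu3Sn•; no H-donor is present to intercept the slow closure, and the E-alkenes geometrically block 1,5- and 1,6-H transfer and small-ring closures; the closest known reactions are Keck/Baldwin radical allylation with 2-(sulfonylmethyl)acrylates (SH2′) and Porter-type radical macrocyclisation onto activated alkenes.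

## Compound list

| No. | Name | SMILES | Role |
|---|---|---|---|
| 1 | 3-methylbut-2-enoyl chloride | CC(C)=CC(=O)Cl | starting material |
| 2 | morpholine | C1COCCN1 | starting material |
| 3 | 4-(3-methylbut-2-enoyl)morpholine | CC(C)=CC(=O)N1CCOCC1 | intermediate |
| 4 | N,O-silyl dienyl ketene acetal | C=C(C)C=C(O[Si](C)(C)C(C)(C)C)N1CCOCC1 | intermediate |
| 5 | tert-butyl(but-3-yn-1-yloxy)dimethylsilane | C#CCCO[Si](C)(C)C(C)(C)C | starting material |
| 6 | (E)-5-(TBSO)-3-methylpent-2-en-1-ol | OC/C=C(\C)CCO[Si](C)(C)C(C)(C)C | intermediate |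
| 7 | (E)-5-(TBSO)-3-methylpent-2-enal | O=C/C=C(\C)CCO[Si](C)(C)C(C)(C)C | intermediate |
| 8 | (5S)-hydroxy dienamide | O=C(N1CCOCC1)/C=C(\C)C[C@H](O)/C=C(\C)CCO[Si](C)(C)C(C)(C)C | intermediate |
| 9 | (5S)-acetoxy dienamide | O=C(N1CCOCC1)/C=C(\C)C[C@H](OC(C)=O)/C=C(\C)CCO[Si](C)(C)C(C)(C)C | intermediate |
| 10 | (5S)-acetoxy dienal | O=C/C=C(\C)C[C@H](OC(C)=O)/C=C(\C)CCO[Si](C)(C)C(C)(C)C | intermediate |
| 11 | (5S,9S)-5-hydroxy-9-acetoxy trienamide | O=C(N1CCOCC1)/C=C(\C)C[C@H](O)/C=C(\C)C[C@H](OC(C)=O)/C=C(\C)CCO[Si](C)(C)C(C)(C)C | intermediate |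
| 12 | (5S,9S)-diacetoxy trienamide | O=C(N1CCOCC1)/C=C(\C)C[C@H](OC(C)=O)/C=C(\C)C[C@H](OC(C)=O)/C=C(\C)CCO[Si](C)(C)C(C)(C)C | intermediate |
| 13 | (5S,9S)-diacetoxy-13-TBSO trienal | O=C/C=C(\C)C[C@H](OC(C)=O)/C=C(\C)C[C@H](OC(C)=O)/C=C(\C)CCO[Si](C)(C)C(C)(C)C | intermediate |
| 14 | 13-hydroxy trienal | O=C/C=C(\C)C[C@H](OC(C)=O)/C=C(\C)C[C@H](OC(C)=O)/C=C(\C)CCO | intermediate |
| 15 | 13-iodo trienal | O=C/C=C(\C)C[C@H](OC(C)=O)/C=C(\C)C[C@H](OC(C)=O)/C=C(\C)CCI | intermediate |
| 16 | (3R)-bis-allylic alcohol | C=C[C@@H](O)/C=C(\C)C[C@H](OC(C)=O)/C=C(\C)C[C@H](OC(C)=O)/C=C(\C)CCI | intermediate |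
| 17 | 2-(bromomethyl)acrylic acid | C=C(CBr)C(=O)O | starting material |
| 18 | sodium benzenesulfinate | [Na+].[O-]S(=O)c1ccccc1 | starting material |
| 19 | 2-[(phenylsulfonyl)methyl]acrylic acid | C=C(CS(=O)(=O)c1ccccc1)C(=O)O | intermediate |
| 20 | bis-allylic 2-(sulfonylmethyl)acrylate | C=C[C@@H](OC(=O)C(=C)CS(=O)(=O)c1ccccc1)/C=C(\C)C[C@H](OC(C)=O)/C=C(\C)C[C@H](OC(C)=O)/C=C(\C)CCI | intermediate |
| 21 | (5S)-α-(sulfonylmethyl)butenolide iodide | O=C1O[C@@H](/C=C(\C)C[C@H](OC(C)=O)/C=C(\C)C[C@H](OC(C)=O)/C=C(\C)CCI)C=C1CS(=O)(=O)c2ccccc2 | intermediate |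
| 22 | CID11069750 | C=C1C(=O)O[C@H]2/C=C(\C)C[C@H](OC(C)=O)/C=C(\C)C[C@H](OC(C)=O)/C=C(\C)CC[C@H]12 | target |

## Step count and main risks

Total steps: 17. Longest linear sequence: 14 (compound 5, then steps 3–13 and 15–17).

**1. Step 17, radical SH2′ macrocyclisation**
- Risks: addition to a β-substituted acceptor is slow. H-abstraction from the doubly activated C1–H can compete. Radicals can add to the product's methylene group. The cis/trans facial outcome is uncertain.

**2. Steps 5 and 8, vinylogous Mukaiyama aldol with the 3-methyl dienolate**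
- Risks: E/Z ratio, ee, and acetate ionisation or elimination in step 8.
- Fallback: replace each aldol with a catalytic asymmetric propargylation of the enal using an allenylboronate and a chiral phosphoric acid. Silylate the product, then carry out Negishi carboalumination and formylation. Syn-carbometalation fixes the E geometry mechanistically, and the silyl ethers are exchanged for acetates after ring closure.

**3. Steps 13–16, asymmetric vinylation, fragile bis-allylic ester and RCM to a trisubstituted butenolide**
- Fallback: use a metathesis-free butenolide synthesis.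
  - Zn–ProPhenol addition of methyl propiolate to 15 sets C1.
  - Pd(0)/Bu3SnH syn-hydrostannation with lactonisation gives the α-stannyl butenolide.
  - Iododestannylation and Stille coupling with Bu3SnCH2OH install the hydroxymethyl group.
  - Hata sulfenylation (PhSSPh, PBu3) then gives the α-(phenylthiomethyl)butenolide, in which the allyl sulfide serves as the radical leaving group.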